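**Strategy.** Numbering: C1 is the ring carbon bearing CH2OBz (C7), C2 the olefinic CH, C3 to C6 the oxygenated carbons (C5 the benzoate). The cyclohexene is disconnected at C1–C6 and C4–C5 into furfuryl acetate (C1–C4 and C7; its ring oxygen becomes O4) and vinylene carbonate (C5, C6). One dearomatising exo Diels–Alder reaction closes the carbocycle and sets the all-cis O4/O5/O6 array. It exploits that C1 and C4 are 1,4-related across C2/C3 and that O4, O5, O6 are cis: the signature of an exo 7-oxanorbornene bridged by O4. A rhodium-catalysed anti SN2' hydration finally unveils C1=C2 and trans C3–OH and selects the enantiomer.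

Key step: step 1

Remark: compounds 3 to 6 are racemates and each SMILES shows the enantiomer that step 4 carries on to the target; the ligand antipode in step 4 is the one that gives the configuration drawn for 7, and the choice would be confirmed on the first run.

**Route**

Step 1
Reactants: 1 furfuryl acetate (furan-2-ylmethyl acetate); 2 vinylene carbonate (1,3-dioxol-2-one)
Product: 3 racemic exo cycloadduct (2-oxo-3a,4,7,7a-tetrahydro-4,7-epoxy-1,3-benzodioxol-4-yl)methyl acetate, carbonate ring syn to the oxygen bridge
Conditions: 1 (3 equiv), 2 (1 equiv), BHT (1 mol %), neat, sealed tube, 130 °C, 48 h; exo isomer separated by chromatography and crystallisation, endo isomer re-heated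
Reagents that add atoms: vinylene carbonate (compound 2), O=C1OC=CO1
Why: Concerted, suprafacial thermal [4+2] cycloaddition (furan Diels–Alder, a dearomatisation) between the 2- and 5-positions of the furan and the cis-enediol carbonate; the closest precedent is the cycloaddition of furan itself with vinylene carbonate. The six-membered carbocycle is closed in the [4+2] mode, C1–C6 and C4–C5 forming in one transition state, and the furan oxygen becomes the one-atom bridge of a 7-oxabicyclo[2.2.1]heptene. The bridgeheads C1 and C4 and the cis ring fusion at C5/C6 follow from suprafacial addition of the ring-locked Z-dienophile. The exo orientation of the carbonate (syn to the bridge oxygen, later the all-cis O4/O5/O6 array) is the thermodynamic outcome of this reversible cycloaddition. The selectivity needed is exo over endo, secured by equilibration at 130 °C and recycling of the endo isomer; no regiochemical question arises because the dienophile is symmetric. The adduct is racemic, and the absolute configuration is selected in step 4.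

Step 2
Reactants: 3 racemic exo cycloadduct
Product: 4 racemic 1-(hydroxymethyl)-7-oxabicyclo[2.2.1]hept-5-ene-2-exo,3-exo-diol
Conditions: K2CO3 (0.2 equiv), MeOH, 0 °C to rt; neutralise with acidic resin, concentrate
Reagents that add atoms: none
Why: Base-catalysed transesterification (Zemplén-type methanolysis) cleaves the acetate and the strained five-membered carbonate at the acyl carbons only, so all stereocenters are untouched and the base-stable oxanorbornene survives.

Step 3
Reactants: 4 racemic triol
Product: 6 racemic [3-exo-(benzoyloxy)-2-exo-hydroxy-7-oxabicyclo[2.2.1]hept-5-en-1-yl]methyl benzoate, via primary monobenzoate 5 (not isolated)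
Conditions: BzCl (2.1 equiv, two portions), pyridine, CH2Cl2, −40 to 0 °C
Reagents that add atoms: benzoyl chloride, O=C(Cl)c1ccccc1
Why: Sterically controlled acylation should benzoylate the primary hydroxyl and then the secondary hydroxyl next to the unsubstituted bridgehead (C5 of the target), while the hydroxyl wedged between the quaternary bridgehead and the new benzoyloxymethyl group (C6) stays free; no stereocenter is formed.

Step 4
Reactants: 6 racemic dibenzoate
Product: 7 [(3R,4S,5R,6R)-5-(benzoyloxy)-3,4,6-trihydroxycyclohex-1-en-1-yl]methyl benzoate (target)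
Conditions: [Rh(cod)2]OTf (5 mol %), the Josiphos ligand 1-[2-(diphenylphosphino)ferrocenyl]ethyldi-tert-butylphosphine (6 mol %; enantiomer chosen for (3R,4S,5R,6R)-7), H2O (10 equiv), THF, 60 °C; neutral silica chromatography
Reagents that add atoms: water, O
Why: Rhodium-catalysed asymmetric ring opening of an oxabicyclic alkene, run as a regiodivergent resolution: the chiral monovalent rhodium catalyst inserts from the exo face into the bridgehead C–O bond it prefers, water then attacks the allyl-rhodium species in an SN2' sense anti to the metal (endo face), which sets C3 trans to the C4 hydroxyl, and only in the enantiomer drawn is the attacked carbon the one remote from the substituted bridgehead, so that this enantiomer alone should give the C1=C2 alkene of 7 while its mirror image is opened next to the bridgehead and ends as a separable regioisomer.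

**Compound list**

1 | furfuryl acetate (furan-2-ylmethyl acetate) | CC(=O)OCc1ccco1 | starting material
2 | vinylene carbonate (1,3-dioxol-2-one) | O=C1OC=CO1 | starting material
3 | racemic exo cycloadduct, (2-oxo-3a,4,7,7a-tetrahydro-4,7-epoxy-1,3-benzodioxol-4-yl)methyl acetate, carbonate syn to the oxygen bridge | CC(=O)OC[C@]12C=C[C@H](O1)[C@@H]3OC(=O)O[C@H]23 | intermediate
4 | racemic 1-(hydroxymethyl)-7-oxabicyclo[2.2.1]hept-5-ene-2-exo,3-exo-diol; enantiomer drawn (1S,2S,3R,4S) | OC[C@]12C=C[C@H](O1)[C@H](O)[C@@H]2O | intermediate
5 | racemic (2-exo,3-exo-dihydroxy-7-oxabicyclo[2.2.1]hept-5-en-1-yl)methyl benzoate (primary monobenzoate) | O=C(OC[C@]12C=C[C@H](O1)[C@H](O)[C@@H]2O)c1ccccc1 | intermediate (not isolated)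
6 | racemic [3-exo-(benzoyloxy)-2-exo-hydroxy-7-oxabicyclo[2.2.1]hept-5-en-1-yl]methyl benzoate; enantiomer drawn (1S,2S,3R,4S) | O=C(OC[C@]12C=C[C@H](O1)[C@H](OC(=O)c1ccccc1)[C@@H]2O)c1ccccc1 | intermediate
7 | [(3R,4S,5R,6R)-5-(benzoyloxy)-3,4,6-trihydroxycyclohex-1-en-1-yl]methyl benzoate | O=C(OCC1=C[C@@H](O)[C@H](O)[C@H](OC(=O)c2ccccc2)[C@@H]1O)c1ccccc1 | target

**Count and risks**

Total steps: 4. Longest linear sequence: 4.

Steps most likely to fail:

1. Step 4. Capture of the allyl-rhodium species by water may be slow, rhodium hydride may isomerise the allylic alcohols to ketones, and incomplete regiodivergence would erode the enantiomeric purity. Fallback, setting out from 6: the same catalyst is used with 4-methoxybenzyl alcohol (3 equiv, THF, 60 °C) as the oxygen nucleophile, so that the C3 oxygen arrives masked as an ether that cannot isomerise. This should give [(3R,4S,5R,6R)-5-(benzoyloxy)-4,6-dihydroxy-3-[(4-methoxybenzyl)oxy]cyclohex-1-en-1-yl]methyl benzoate F1, again separable from the regioisomer of the other enantiomer. Oxidative cleavage with DDQ in CH2Cl2/pH 7 buffer at 0 °C then returns to the route at 7.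

2. Step 1. The cycloaddition may stall, vinylene carbonate may polymerise, or the exo/endo ratio may stay poor. Fallback, setting out from 1: 1 is heated with (E)-1,2-bis(phenylsulfonyl)ethene (an acetylene equivalent) in toluene at 90 °C to give the racemic trans-bis(phenylsulfonyl) cycloadduct F2. Reductive elimination with sodium amalgam (NaH2PO4, MeOH/THF, −20 °C) gives the achiral (7-oxabicyclo[2.2.1]hepta-2,5-dien-1-yl)methyl acetate F3. Its two alkenes are enantiotopic, so one exo-selective dihydroxylation (OsO4 cat., NMO 1 equiv, acetone/water, 0 °C) should give racemic (2-exo,3-exo-dihydroxy-7-oxabicyclo[2.2.1]hept-5-en-1-yl)methyl acetate F4 with the diol necessarily syn to the bridge. Methanolysis (K2CO3, MeOH) comes back to the route at 4.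

3. Step 3. Site selectivity between the two secondary hydroxyls may be insufficient, and the benzoate may migrate across the cis-diol. Fallback, setting out from 4: t-Bu2Si(OTf)2 with 2,6-lutidine in DMF at 0 °C, which prefers six-membered rings, should tie the primary oxygen and the adjacent exo oxygen into the racemic di-tert-butylsilylene acetal F5 and leave only the C5 hydroxyl (target numbering) free. Benzoylation (BzCl, pyridine, DMAP) gives the silylene benzoate F6. HF·pyridine in THF at 0 °C releases the racemic 2-exo-hydroxy-1-(hydroxymethyl)-7-oxabicyclo[2.2.1]hept-5-en-3-exo-yl benzoate F7. Selective benzoylation of its primary hydroxyl (BzCl 1.05 equiv, 2,4,6-collidine, CH2Cl2, −40 °C) comes back to the route at 6.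

**Further compounds**

F1 | step 4 | [(3R,4S,5R,6R)-5-(benzoyloxy)-4,6-dihydroxy-3-[(4-methoxybenzyl)oxy]cyclohex-1-en-1-yl]methyl benzoate | O=C(OCC1=C[C@@H](OCc2ccc(OC)cc2)[C@H](O)[C@H](OC(=O)c2ccccc2)[C@@H]1O)c1ccccc1
F2 | step 1 | racemic [2,3-trans-bis(phenylsulfonyl)-7-oxabicyclo[2.2.1]hept-5-en-1-yl]methyl acetate (one of the two trans diastereomers drawn) | CC(=O)OC[C@]12C=C[C@H](O1)[C@H](S(=O)(=O)c1ccccc1)[C@H]2S(=O)(=O)c1ccccc1
F3 | step 1 | (7-oxabicyclo[2.2.1]hepta-2,5-dien-1-yl)methyl acetate (achiral) | CC(=O)OCC12C=CC(O1)C=C2
F4 | step 1 | racemic (2-exo,3-exo-dihydroxy-7-oxabicyclo[2.2.1]hept-5-en-1-yl)methyl acetate | CC(=O)OC[C@]12C=C[C@H](O1)[C@H](O)[C@@H]2O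
F5 | step 3 | racemic di-tert-butylsilylene acetal bridging the primary oxygen and the 2-exo oxygen of 4, 3-exo hydroxyl free | CC(C)(C)[Si]1(C(C)(C)C)OC[C@]23C=C[C@H](O2)[C@H](O)[C@@H]3O1
F6 | step 3 | racemic 3-exo benzoate of the silylene acetal F5 | CC(C)(C)[Si]1(C(C)(C)C)OC[C@]23C=C[C@H](O2)[C@H](OC(=O)c2ccccc2)[C@@H]3O1
F7 | step 3 | racemic 2-exo-hydroxy-1-(hydroxymethyl)-7-oxabicyclo[2.2.1]hept-5-en-3-exo-yl benzoate | OC[C@]12C=C[C@H](O1)[C@H](OC(=O)c1ccccc1)[C@@H]2O
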